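The trap in repeating this run is to watch the substrate fall, since a falling substrate does not say which step took it.

    substrate + enzyme → target + enzyme, rate k1*[substrate]*[enzyme]/(1 + ([substrate]/Km1) + ([target]/Kp1)) (Km1 = 21.3 mM, Kp1 = 6.30 mM, k1 = 697 L mol⁻¹ s⁻¹)
    substrate → uncatalysed product (k2 = 8.35 × 10⁻⁵ s⁻¹)
    2 enzyme → spent catalyst (k3 = 90.3 L mol⁻¹ s⁻¹)

| setting | noon | midnight |
|---|---|---|
| substrate | 11 mM | 11 mM |
| enzyme | 0.02 mol% | 0.06 mol% |
| time | 6.0 h | 6.0 h |

- which of these there is most of at the end, counted by the substrate in it, noon (uncatalysed product / substrate / target)
- which of these there is most of at the end, counted by the substrate in it, midnight (uncatalysed product / substrate / target)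
- amount of the one of these that there is most of at the end, in percent of the substrate charged, noon
- amount of the one of these that there is most of at the end, in percent of the substrate charged, midnight

- a doubled species enters its step squared and goes two at a time
- run time (noon): 6.0 h

I reckoned with rates, not concentrations. The enzyme turns substrate into target, while the background step turns substrate into uncatalysed product. Call R the first rate over the second, and D the denominator of the enzyme's rate law.

At noon the enzyme started at 0.00220 mM, and R began at 12.1. Two things slowed the enzyme's side. I gave the target its full charge in D, so D went from 1.52 to 2.75, a factor of 1.81. The enzyme also pairs off into spent catalyst, with a first half-life of 0.699 h, so it falls by a factor of one plus the time over that half-life.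

With the larger D, the substrate's lifetime under both steps was 0.433 h. By then the enzyme had fallen by a factor of 1.62.

The closing ratio is R one substrate lifetime into the run, with the target's inhibition at full strength. It is a selectivity factor for that one moment, which came earlier than the end of the run. At noon it came to 4.13.

The run lasted far longer than that lifetime, so I expected the substrate to be used up and the target's share to be R/(R+1) at the closing ratio. That gave target at noon, at 80.5 %.

Midnight charged 3.00 times the enzyme, or 0.00660 mM. Its half-life was 0.233 h and its substrate lifetime 0.158 h, so its closing ratio was 12.0. That gave target at 92.3 %.

The forecast named target at noon with 83.7 % and target at midnight with 92.7 %, holding that “product inhibition holds D near 2.5”. My D was larger than that, and my noon share was smaller.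

The simulation gave target at 84.0 % at noon and target at 92.8 % at midnight, so the forecast stood. Noon still held 84.1 % target after 60.0 h. Its end readings put target over uncatalysed product at 5.37, above my closing ratio of 4.13. A neighbour flask took noon's recipe with 2.8 mM of substrate. There the enzyme's half-life was 2.75 h and the substrate's lifetime 0.785 h, so the closing ratio was 2.52, a target share of 71.6 %. That flask ended with 74.3 % target.

The constants belong to no real substance; the run is a simulation.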